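The dihydrofuran ring is cut at C3–C3a and C7a–O1. C7a lies between the C7 methoxy group and C3a–H, so an aryl iodide with iodine on C7a has a single free ortho position. Under palladium/norbornene catalysis that C–H is alkylated by the non-benzylic carbon of a cis-epoxide spanning C2 and C3, with inversion, and the freed C2 alkoxide is then arylated at the ipso carbon. One operation forms two bonds, the five-membered ring and the trans C2/C3 relationship. The precursors are methyl 4-iodo-3-methoxybenzoate and an enantioenriched cis-epoxide carrying the MOM-protected ring B on C2 and a silyloxymethyl group on C3.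

Key step: step 6

Assumption: O1, C2, C3, C3a, C7 and C7a are the locants of the 2,3-dihydro-1-benzofuran core, ring B is the aryl group on C2, and compounds 1, 5 and 9 are bought.

Step 1
Reactants: 1 5-bromo-2-hydroxy-3-methoxybenzaldehyde
Product: 3 5-bromo-3-methoxybenzene-1,2-diol, via aryl formate 2 (not isolated)
Conditions: H2O2 (30 % aq), NaOH (aq), THF, 0 °C to rt; then HCl (aq) to pH 3
Reagents that add atoms: hydrogen peroxide, OO
Why: Dakin oxidation: hydroperoxide adds to the aldehyde of the ortho-hydroxybenzaldehyde, the aryl group migrates to oxygen and the formate 2 is saponified in the same pot, which turns C–CHO into C–OH and leaves the aryl bromide untouched.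

Step 2
Reactants: 3 5-bromo-3-methoxybenzene-1,2-diol
Product: 4 5-bromo-1-methoxy-2,3-bis(methoxymethoxy)benzene
Conditions: MOMCl, iPr2NEt, CH2Cl2, 0 °C to rt
Reagents that add atoms: chloromethyl methyl ether, COCCl
Why: Double Williamson-type O-alkylation of the catechol gives acetals that are inert to base, hydride, palladium and mild oxidants and are removed by dilute acid at the end.

Step 3
Reactants: 4 5-bromo-1-methoxy-2,3-bis(methoxymethoxy)benzene; 5 tert-butyldimethyl(prop-2-yn-1-yloxy)silane
Product: 6 tert-butyl({3-[3-methoxy-4,5-bis(methoxymethoxy)phenyl]prop-2-yn-1-yl}oxy)dimethylsilane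
Conditions: PdCl2(MeCN)2 (2 mol %), XPhos (6 mol %), Cs2CO3, MeCN, 80 °C
Reagents that add atoms: none
Why: Copper-free Sonogashira coupling: the bulky electron-rich biarylphosphine lets zerovalent palladium insert into the electron-rich aryl bromide, leaving copper out suppresses alkyne homocoupling, and the propargylic silyl ether is inert.

Step 4
Reactants: 6 tert-butyl({3-[3-methoxy-4,5-bis(methoxymethoxy)phenyl]prop-2-yn-1-yl}oxy)dimethylsilane
Product: 7 tert-butyl({(2Z)-3-[3-methoxy-4,5-bis(methoxymethoxy)phenyl]prop-2-en-1-yl}oxy)dimethylsilane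
Conditions: H2 (1 atm), Pd/CaCO3 poisoned with Pb(OAc)2 (Lindlar catalyst), quinoline, EtOAc, rt
Reagents that add atoms: none
Why: Lindlar semi-hydrogenation delivers both hydrogens to one face of the alkyne on the poisoned palladium surface, which gives the Z-alkene and stops before the alkane.

Step 5
Reactants: 7 tert-butyl({(2Z)-3-[3-methoxy-4,5-bis(methoxymethoxy)phenyl]prop-2-en-1-yl}oxy)dimethylsilane
Product: 8 tert-butyl({(2R,3S)-3-[3-methoxy-4,5-bis(methoxymethoxy)phenyl]oxiran-2-yl}methoxy)dimethylsilane (cis-epoxide)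
Conditions: (S,S)-[N,N'-bis(3,5-di-tert-butylsalicylidene)-1,2-cyclohexanediaminato]manganese chloride, (S,S)-(salen)MnCl (5 mol %), 4-phenylpyridine N-oxide, NaOCl (aq, pH 11.3), CH2Cl2, 0 °C
Reagents that add atoms: sodium hypochlorite, [Na+].[O-]Cl
Why: Jacobsen–Katsuki epoxidation: cis-disubstituted aryl-conjugated alkenes are the best substrate class for the manganese-oxo salen catalyst, the (S,S)-catalyst is expected (as with cis-β-methylstyrene and indene) to give the S configuration at the benzylic carbon, and because the cis geometry is carried over both epoxide stereocentres (2R,3S) are fixed by the catalyst in this step.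

Step 6
Reactants: 8 tert-butyl({(2R,3S)-3-[3-methoxy-4,5-bis(methoxymethoxy)phenyl]oxiran-2-yl}methoxy)dimethylsilane; 9 methyl 4-iodo-3-methoxybenzoate
Product: 10 methyl (2R,3S)-3-{[(tert-butyldimethylsilyl)oxy]methyl}-7-methoxy-2-[3-methoxy-4,5-bis(methoxymethoxy)phenyl]-2,3-dihydro-1-benzofuran-5-carboxylate (2,3-trans)
Conditions: Pd(OAc)2 (10 mol %), XPhos (20 mol %), potassium 5-norbornene-2-carboxylate (50 mol %), K2CO3 (2 equiv), NMP, 80 °C, Ar
Reagents that add atoms: none
Why: Proposed new method: oxidative addition of 9 to zerovalent palladium, norbornene insertion and carbonate-assisted palladation of C3a–H (the only free ortho position) should give the aryl–norbornyl palladacycle, whose divalent palladium centre attacks the CH2OSi-bearing carbon of 8 from the side opposite the oxirane oxygen; reductive elimination from tetravalent palladium then forms C3–C3a, norbornene is expelled by β-carbon elimination, and the resulting six-membered aryl-palladium alkoxide closes the dihydrofuran ring by C7a–O1 reductive elimination, an intramolecular C–O coupling. The closest known reactions are the palladium/norbornene annulation of ortho-substituted aryl iodides with terminal epoxides to 2-substituted 2,3-dihydrobenzofurans and the stereoinvertive Catellani ortho-alkylation with secondary alkyl iodides; the new element is a 2,3-disubstituted epoxide. The C3 stereocentre is set by substrate control through SN2 inversion at the epoxide carbon, while C2 and its oxygen are carried over untouched, so the cis-epoxide maps onto the 2,3-trans ring. The step needs attack at the non-benzylic carbon: the crowded palladacycle should prefer the carbon flanked by the slim CH2OSi arm, the carbonate-buffered medium free of Lewis acids gives the benzylic C–O bond no help to ionise, and the 4-oxygen of ring B, twisted out of plane by its two oxygen neighbours, donates only weakly. The C7 methoxy group blocks the second ortho site, which limits alkylation to one position and lets norbornene leave, and the silyl ether is a poor β-leaving group on the alkyl-palladium intermediate.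

Step 7
Reactants: 10 methyl (2R,3S)-3-{[(tert-butyldimethylsilyl)oxy]methyl}-7-methoxy-2-[3-methoxy-4,5-bis(methoxymethoxy)phenyl]-2,3-dihydro-1-benzofuran-5-carboxylate
Product: 11 [(2R,3S)-3-{[(tert-butyldimethylsilyl)oxy]methyl}-7-methoxy-2-[3-methoxy-4,5-bis(methoxymethoxy)phenyl]-2,3-dihydro-1-benzofuran-5-yl]methanol
Conditions: iBu2AlH, CH2Cl2, −78 to 0 °C; potassium sodium tartrate (aq)
Reagents that add atoms: none
Why: Hydride reduction of the aryl methyl ester with DIBAL-H gives the benzylic alcohol after aqueous work-up and leaves acetals, silyl ether and both stereocentres alone.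

Step 8
Reactants: 11 [(2R,3S)-3-{[(tert-butyldimethylsilyl)oxy]methyl}-7-methoxy-2-[3-methoxy-4,5-bis(methoxymethoxy)phenyl]-2,3-dihydro-1-benzofuran-5-yl]methanol
Product: 12 (2R,3S)-3-{[(tert-butyldimethylsilyl)oxy]methyl}-7-methoxy-2-[3-methoxy-4,5-bis(methoxymethoxy)phenyl]-2,3-dihydro-1-benzofuran-5-carbaldehyde
Conditions: activated MnO2, CH2Cl2, rt
Reagents that add atoms: none
Why: Activated MnO2 oxidises benzylic alcohols selectively to aldehydes at room temperature without over-oxidation and without touching the protected ring B.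

Step 9
Reactants: 12 (2R,3S)-3-{[(tert-butyldimethylsilyl)oxy]methyl}-7-methoxy-2-[3-methoxy-4,5-bis(methoxymethoxy)phenyl]-2,3-dihydro-1-benzofuran-5-carbaldehyde
Product: 13 (2E)-3-[(2R,3S)-3-{[(tert-butyldimethylsilyl)oxy]methyl}-7-methoxy-2-[3-methoxy-4,5-bis(methoxymethoxy)phenyl]-2,3-dihydro-1-benzofuran-5-yl]prop-2-enal
Conditions: Ph3P=CHCHO (1.3 equiv), toluene, 80 °C
Reagents that add atoms: (triphenylphosphoranylidene)acetaldehyde, O=CC=P(c1ccccc1)(c1ccccc1)c1ccccc1
Why: Wittig olefination with the formyl-stabilised ylide gives the E-enal under the usual preference of stabilised ylides, and a small excess with monitoring limits a second homologation.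

Step 10
Reactants: 13 (2E)-3-[(2R,3S)-3-{[(tert-butyldimethylsilyl)oxy]methyl}-7-methoxy-2-[3-methoxy-4,5-bis(methoxymethoxy)phenyl]-2,3-dihydro-1-benzofuran-5-yl]prop-2-enal
Product: 14 cassyformin, (2E)-3-[(2R,3S)-2-(3,4-dihydroxy-5-methoxyphenyl)-3-(hydroxymethyl)-7-methoxy-2,3-dihydro-1-benzofuran-5-yl]prop-2-enal
Conditions: 3 M HCl (aq), THF, 40 °C
Reagents that add atoms: none
Why: Acid hydrolysis cleaves the two aryl MOM acetals and the primary silyl ether in one operation; no stereocentre is touched, and should the C2–O1 bond ionise reversibly, reclosure anti to the C3 substituent returns the trans ring with C3 intact.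

Compound list
1 | 5-bromo-2-hydroxy-3-methoxybenzaldehyde | COc1cc(Br)cc(C=O)c1O | starting material
2 | 5-bromo-2-hydroxy-3-methoxyphenyl formate | COc1cc(Br)cc(OC=O)c1O | intermediate
3 | 5-bromo-3-methoxybenzene-1,2-diol | COc1cc(Br)cc(O)c1O | intermediate
4 | 5-bromo-1-methoxy-2,3-bis(methoxymethoxy)benzene | COc1cc(Br)cc(OCOC)c1OCOC | intermediate
5 | tert-butyldimethyl(prop-2-yn-1-yloxy)silane | C#CCO[Si](C)(C)C(C)(C)C | starting material
6 | tert-butyl({3-[3-methoxy-4,5-bis(methoxymethoxy)phenyl]prop-2-yn-1-yl}oxy)dimethylsilane | COc1cc(C#CCO[Si](C)(C)C(C)(C)C)cc(OCOC)c1OCOC | intermediate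
7 | tert-butyl({(2Z)-3-[3-methoxy-4,5-bis(methoxymethoxy)phenyl]prop-2-en-1-yl}oxy)dimethylsilane | COc1cc(/C=C\CO[Si](C)(C)C(C)(C)C)cc(OCOC)c1OCOC | intermediate
8 | tert-butyl({(2R,3S)-3-[3-methoxy-4,5-bis(methoxymethoxy)phenyl]oxiran-2-yl}methoxy)dimethylsilane (cis) | COc1cc([C@@H]2O[C@@H]2CO[Si](C)(C)C(C)(C)C)cc(OCOC)c1OCOC | intermediate
9 | methyl 4-iodo-3-methoxybenzoate | COC(=O)c1ccc(I)c(OC)c1 | starting material
10 | methyl (2R,3S)-3-{[(tert-butyldimethylsilyl)oxy]methyl}-7-methoxy-2-[3-methoxy-4,5-bis(methoxymethoxy)phenyl]-2,3-dihydro-1-benzofuran-5-carboxylate (trans) | COc1cc([C@@H]2Oc3c(OC)cc(C(=O)OC)cc3[C@H]2CO[Si](C)(C)C(C)(C)C)cc(OCOC)c1OCOC | intermediate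
11 | [(2R,3S)-3-{[(tert-butyldimethylsilyl)oxy]methyl}-7-methoxy-2-[3-methoxy-4,5-bis(methoxymethoxy)phenyl]-2,3-dihydro-1-benzofuran-5-yl]methanol | COc1cc([C@@H]2Oc3c(OC)cc(CO)cc3[C@H]2CO[Si](C)(C)C(C)(C)C)cc(OCOC)c1OCOC | intermediate
12 | (2R,3S)-3-{[(tert-butyldimethylsilyl)oxy]methyl}-7-methoxy-2-[3-methoxy-4,5-bis(methoxymethoxy)phenyl]-2,3-dihydro-1-benzofuran-5-carbaldehyde | COc1cc([C@@H]2Oc3c(OC)cc(C=O)cc3[C@H]2CO[Si](C)(C)C(C)(C)C)cc(OCOC)c1OCOC | intermediate
13 | (2E)-3-[(2R,3S)-3-{[(tert-butyldimethylsilyl)oxy]methyl}-7-methoxy-2-[3-methoxy-4,5-bis(methoxymethoxy)phenyl]-2,3-dihydro-1-benzofuran-5-yl]prop-2-enal | COc1cc([C@@H]2Oc3c(OC)cc(/C=C/C=O)cc3[C@H]2CO[Si](C)(C)C(C)(C)C)cc(OCOC)c1OCOC | intermediate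
14 | cassyformin, (2E)-3-[(2R,3S)-2-(3,4-dihydroxy-5-methoxyphenyl)-3-(hydroxymethyl)-7-methoxy-2,3-dihydro-1-benzofuran-5-yl]prop-2-enal | COc1cc([C@@H]2Oc3c(OC)cc(/C=C/C=O)cc3[C@H]2CO)cc(O)c1O | target

Total step count: 10. Longest linear sequence: 10 steps (1 to 14); 5 and 9 enter as bought fragments at steps 3 and 6.

Steps most likely to fail

Step 6. The palladacycle may open the epoxide at the benzylic carbon instead, or fail to open a disubstituted epoxide at all, so that 9 is consumed by reduction or homocoupling. Iodide may also open and reclose the epoxide and erode its geometry, and the palladium alkoxide may lose the C2 hydrogen by β-hydride elimination. The fallback uses known chemistry, sets out from 4 and rejoins the route at 12. Bromine–lithium exchange on 4 (n-BuLi, THF, −78 °C) and trapping with paraformaldehyde should give [3-methoxy-4,5-bis(methoxymethoxy)phenyl]methanol F1. Mitsunobu etherification (PPh3, DIAD, THF) with purchased methyl 4-hydroxy-3-iodo-5-methoxybenzoate, COC(=O)c1cc(I)c(O)c(OC)c1, should give methyl 3-iodo-5-methoxy-4-{[3-methoxy-4,5-bis(methoxymethoxy)phenyl]methoxy}benzoate F2. Palladium-catalysed coupling of this aryl iodide with methyl diazoacetate (Pd(PPh3)4, Ag2CO3, Et3N, toluene, rt) should give methyl 3-(1-diazo-2-methoxy-2-oxoethyl)-5-methoxy-4-{[3-methoxy-4,5-bis(methoxymethoxy)phenyl]methoxy}benzoate F3. Enantioselective intramolecular carbenoid insertion into the benzylic ether C–H bond follows, with dirhodium tetrakis[N-phthaloyl-(S)-tert-leucinate], Rh2(S-PTTL)4, or its mirror image, whichever gives the 2R series (toluene, −60 °C). It forms C2–C3 and should give the cis product dimethyl (2R,3S)-7-methoxy-2-[3-methoxy-4,5-bis(methoxymethoxy)phenyl]-2,3-dihydro-1-benzofuran-3,5-dicarboxylate F4. NaOMe in MeOH epimerises C3 next to the ester to the trans isomer dimethyl (2R,3R)-7-methoxy-2-[3-methoxy-4,5-bis(methoxymethoxy)phenyl]-2,3-dihydro-1-benzofuran-3,5-dicarboxylate F5. LiAlH4 (THF, 0 °C) reduces both esters to [(2R,3S)-5-(hydroxymethyl)-7-methoxy-2-[3-methoxy-4,5-bis(methoxymethoxy)phenyl]-2,3-dihydro-1-benzofuran-3-yl]methanol F6. MnO2 oxidises only the benzylic alcohol to (2R,3S)-3-(hydroxymethyl)-7-methoxy-2-[3-methoxy-4,5-bis(methoxymethoxy)phenyl]-2,3-dihydro-1-benzofuran-5-carbaldehyde F7, and TBSCl with imidazole in DMF then gives 12.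

Step 5. Oxygen transfer from the manganese-oxo species is stepwise, so rotation in the benzylic radical can leak cis geometry into trans epoxide. Facial selectivity may also drop with the allylic silyloxy group, and the electron-rich ring may be oxidised. The fallback sets out from 7 and rejoins at 8. Desilylation of 7 (Bu4NF, THF) should give (2Z)-3-[3-methoxy-4,5-bis(methoxymethoxy)phenyl]prop-2-en-1-ol F8. Sharpless asymmetric epoxidation (Ti(OiPr)4, D-(−)-diisopropyl tartrate, t-BuOOH, 4 Å sieves, CH2Cl2, −20 °C) transfers oxygen in a concerted, geometry-retaining step inside the titanium–tartrate–allyl alkoxide complex and should give {(2R,3S)-3-[3-methoxy-4,5-bis(methoxymethoxy)phenyl]oxiran-2-yl}methanol F9. TBSCl with imidazole returns 8.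

Step 10. The acid needed to cleave the acetals may also add water across the enal or oligomerise it, and the freed catechol may oxidise during the longer exposure. The fallback sets out from 12 and rejoins at 14, so that acid never meets the enal. Treatment of 12 with 3 M HCl (aq) in THF removes both MOM groups and the silyl ether at the aldehyde stage and should give (2R,3S)-2-(3,4-dihydroxy-5-methoxyphenyl)-3-(hydroxymethyl)-7-methoxy-2,3-dihydro-1-benzofuran-5-carbaldehyde F10. Wittig olefination of this unprotected aldehyde with Ph3P=CHCHO (THF, 60 °C), a weakly basic ylide that tolerates free phenols, then gives 14.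

Further compounds
F1 | step 6 | [3-methoxy-4,5-bis(methoxymethoxy)phenyl]methanol | COc1cc(CO)cc(OCOC)c1OCOC
F2 | step 6 | methyl 3-iodo-5-methoxy-4-{[3-methoxy-4,5-bis(methoxymethoxy)phenyl]methoxy}benzoate | COC(=O)c1cc(I)c(OCc2cc(OC)c(OCOC)c(OCOC)c2)c(OC)c1
F3 | step 6 | methyl 3-(1-diazo-2-methoxy-2-oxoethyl)-5-methoxy-4-{[3-methoxy-4,5-bis(methoxymethoxy)phenyl]methoxy}benzoate | COC(=O)C(=[N+]=[N-])c1cc(C(=O)OC)cc(OC)c1OCc1cc(OC)c(OCOC)c(OCOC)c1
F4 | step 6 | dimethyl (2R,3S)-7-methoxy-2-[3-methoxy-4,5-bis(methoxymethoxy)phenyl]-2,3-dihydro-1-benzofuran-3,5-dicarboxylate (cis) | COc1cc([C@@H]2Oc3c(OC)cc(C(=O)OC)cc3[C@@H]2C(=O)OC)cc(OCOC)c1OCOC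
F5 | step 6 | dimethyl (2R,3R)-7-methoxy-2-[3-methoxy-4,5-bis(methoxymethoxy)phenyl]-2,3-dihydro-1-benzofuran-3,5-dicarboxylate (trans) | COc1cc([C@@H]2Oc3c(OC)cc(C(=O)OC)cc3[C@H]2C(=O)OC)cc(OCOC)c1OCOC
F6 | step 6 | [(2R,3S)-5-(hydroxymethyl)-7-methoxy-2-[3-methoxy-4,5-bis(methoxymethoxy)phenyl]-2,3-dihydro-1-benzofuran-3-yl]methanol | COc1cc([C@@H]2Oc3c(OC)cc(CO)cc3[C@H]2CO)cc(OCOC)c1OCOC
F7 | step 6 | (2R,3S)-3-(hydroxymethyl)-7-methoxy-2-[3-methoxy-4,5-bis(methoxymethoxy)phenyl]-2,3-dihydro-1-benzofuran-5-carbaldehyde | COc1cc([C@@H]2Oc3c(OC)cc(C=O)cc3[C@H]2CO)cc(OCOC)c1OCOC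
F8 | step 5 | (2Z)-3-[3-methoxy-4,5-bis(methoxymethoxy)phenyl]prop-2-en-1-ol | COc1cc(/C=C\CO)cc(OCOC)c1OCOC
F9 | step 5 | {(2R,3S)-3-[3-methoxy-4,5-bis(methoxymethoxy)phenyl]oxiran-2-yl}methanol (cis) | COc1cc([C@@H]2O[C@@H]2CO)cc(OCOC)c1OCOC
F10 | step 10 | (2R,3S)-2-(3,4-dihydroxy-5-methoxyphenyl)-3-(hydroxymethyl)-7-methoxy-2,3-dihydro-1-benzofuran-5-carbaldehyde | COc1cc([C@@H]2Oc3c(OC)cc(C=O)cc3[C@H]2CO)cc(O)c1O
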